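**Retrosynthetic overview**
- Target 18 comes from aldehyde 16 by NaBH4 reduction and desilylation, so only ring B has to be made; ring A and the dimethoxyphenyl ring are bought.
- Key disconnection C1–C2: C1 is the methine between ring A (at C8a) and the 3,4-dimethoxyphenyl ring, so it can be a stabilized diarylmethyl cation. C2 is the alpha carbon of the C9 aldehyde (the later CH2OH on C2), and C3=C4 is already in place on ring A.
- Precursor 15 comes from lactone 12, which comes from Stobbe half ester 10 (this fixes the E alkene and differentiates the two carboxyl carbons), made from aldehyde 8 and dimethyl succinate.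
- Aldehyde 8 comes from 2-bromo-3,4,5-trimethoxybenzaldehyde (as its acetal, by Br/Li exchange) and veratraldehyde. Ring B is the only ring formed in the route.

Key step: step 10

Remark: the benzhydryl oxygen is carried as its methyl ether instead of the free carbinol. It is inert to the base, hydride and silylation steps, cannot add to the neighbouring unsaturated ester, and is ionized in the key step like the carbinol, with methanol as leaving group.
Remark (assumption): the sense of induction at C2 is taken from the usual shielding model of the imidazolidinone; should it prove opposite, the (5R) catalyst is used with no other change.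
Abbreviation: Ar* = 2-[(3,4-dimethoxyphenyl)(methoxy)methyl]-3,4,5-trimethoxyphenyl (racemic at the ether carbon).

**Route**

Step 1
Reactants: 1 3,4,5-trimethoxybenzaldehyde
Product: 2 2-bromo-3,4,5-trimethoxybenzaldehyde
Conditions: NBS, CHCl3, reflux
Reagents that add atoms: N-bromosuccinimide, O=C1CCC(=O)N1Br
Why: Electrophilic aromatic bromination; the two free ring positions are equivalent and activated by ortho and para methoxy groups, so one monobromide should form.

Step 2
Reactants: 2 2-bromo-3,4,5-trimethoxybenzaldehyde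
Product: 3 2-bromo-1-(dimethoxymethyl)-3,4,5-trimethoxybenzene
Conditions: HC(OMe)3, p-TsOH (cat.), MeOH, rt
Reagents that add atoms: trimethyl orthoformate, COC(OC)OC; methanol, CO
Why: Acid-catalysed acetalization driven by the orthoformate as water scavenger masks the aldehyde against n-BuLi.

Step 3
Reactants: 3 2-bromo-1-(dimethoxymethyl)-3,4,5-trimethoxybenzene; 4 3,4-dimethoxybenzaldehyde (veratraldehyde)
Product: 7 1-(dimethoxymethyl)-2-[(3,4-dimethoxyphenyl)(methoxy)methyl]-3,4,5-trimethoxybenzene (racemic), via aryllithium 5 (not isolated), via lithium alkoxide 6 (not isolated)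
Conditions: n-BuLi, THF, −78 °C; 4, −78 °C; then MeI (excess), DMPU, −78 °C → rt; aq. NaHCO3
Reagents that add atoms: methyl iodide, CI
Why: Bromine–lithium exchange, 1,2-addition of the aryllithium to the aldehyde and Williamson-type O-methylation of the alkoxide in the dipolar medium are done in one flask, so the carbinol never meets the neighbouring acetal under protic conditions; the new stereocenter is racemic and is erased in step 10.

Step 4
Reactants: 7 1-(dimethoxymethyl)-2-[(3,4-dimethoxyphenyl)(methoxy)methyl]-3,4,5-trimethoxybenzene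
Product: 8 2-[(3,4-dimethoxyphenyl)(methoxy)methyl]-3,4,5-trimethoxybenzaldehyde (racemic)
Conditions: PPTS (10 mol %), acetone/H2O 10:1, rt
Reagents that add atoms: water, O
Why: Acetal hydrolysis; the dimethyl acetal of an electron-rich benzaldehyde should cleave under a weak acid well before the diarylmethyl methyl ether ionizes.

Step 5
Reactants: 8 2-[(3,4-dimethoxyphenyl)(methoxy)methyl]-3,4,5-trimethoxybenzaldehyde; 9 dimethyl succinate
Product: 10 (3E)-4-Ar*-3-(methoxycarbonyl)but-3-enoic acid
Conditions: NaOMe, MeOH, reflux; then cold 1 M HCl to pH 3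
Reagents that add atoms: none
Why: Stobbe condensation (aldol addition, paraconate lactone, E1cB ring opening) should give the (E) half ester with the aryl group cis to CH2CO2H, and it delivers the two carboxyl carbons already differentiated as ester and acid.

Step 6
Reactants: 10 (3E)-4-Ar*-3-(methoxycarbonyl)but-3-enoic acid
Product: 12 (4E)-4-(Ar*-methylidene)oxolan-2-one, via hydroxy acid 11 (not isolated)
Conditions: i-Bu2AlH (4 equiv), CH2Cl2, −78 → −40 °C; aq. potassium sodium tartrate; then aq. citric acid (pH 3–4), rt
Reagents that add atoms: none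
Why: Chemoselective hydride reduction: the acid is converted at once into an aluminium carboxylate that resists hydride at low temperature, the conjugated ester is reduced 1,2 to the allylic alcohol, and the gamma-hydroxy acid lactonizes on mild acidification.

Step 7
Reactants: 12 (4E)-4-(Ar*-methylidene)oxolan-2-one
Product: 13 (3E)-4-Ar*-3-(hydroxymethyl)-N-methoxy-N-methylbut-3-enamide
Conditions: MeNH(OMe)·HCl, i-PrMgCl, THF, −20 → 0 °C; aq. NH4Cl
Reagents that add atoms: N,O-dimethylhydroxylamine hydrochloride, CNOC.Cl
Why: Aminolysis of the lactone by the chloromagnesium amide gives the open N-methoxy-N-methylamide; the reagent is not Lewis acidic, so the benzhydryl ether should survive, and the low temperature should keep the alkene from migrating.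

Step 8
Reactants: 13 (3E)-4-Ar*-3-(hydroxymethyl)-N-methoxy-N-methylbut-3-enamide
Product: 14 (3E)-3-({[tert-butyl(dimethyl)silyl]oxy}methyl)-4-Ar*-N-methoxy-N-methylbut-3-enamide
Conditions: TBSCl, imidazole, DMF, 0 °C → rt (crude 13, at once)
Reagents that add atoms: tert-butyldimethylsilyl chloride, CC(C)(C)[Si](C)(C)Cl
Why: Silylation of the primary allylic alcohol blocks re-closure to the lactone and installs the C3 silyloxymethyl group.

Step 9
Reactants: 14 (3E)-3-({[tert-butyl(dimethyl)silyl]oxy}methyl)-4-Ar*-N-methoxy-N-methylbut-3-enamide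
Product: 15 (3E)-3-({[tert-butyl(dimethyl)silyl]oxy}methyl)-4-Ar*-but-3-enal
Conditions: i-Bu2AlH (1.3 equiv), THF, −78 °C; aq. potassium sodium tartrate, 0 °C
Reagents that add atoms: none
Why: Partial reduction of the N-methoxy-N-methylamide through its chelated aluminium hemiaminal releases the aldehyde only on the cold, near-neutral work-up, which should keep the alkene out of conjugation with the aldehyde.

Step 10
Reactants: 15 (3E)-3-({[tert-butyl(dimethyl)silyl]oxy}methyl)-4-Ar*-but-3-enal
Product: 16 (1R,2S)-3-({[tert-butyl(dimethyl)silyl]oxy}methyl)-1-(3,4-dimethoxyphenyl)-6,7,8-trimethoxy-1,2-dihydronaphthalene-2-carbaldehyde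
Conditions: (S)-5-benzyl-2,2,3-trimethylimidazolidin-4-one·CF3CO2H (20 mol %), CH2Cl2/(CF3)2CHOH 9:1, H2O (2 equiv), 0.02 M, −20 °C
Reagents that add atoms: none
Why: Proposed new method: the amine condenses with the aldehyde of 15 to an (E)-enamine (a dienamine through C3=C4) while the acidic, ionizing medium turns the benzhydryl methyl ether into a diarylmethyl cation at C1, stabilized by the para methoxy groups of both rings and twisted out of the plane of ring A by its two ortho substituents so that its empty orbital points at C2; enamine carbon C2 attacks C1 and hydrolysis of the iminium returns the catalyst. The closest known reaction type is the intermolecular organocatalytic enantioselective alpha-alkylation of aldehydes with diarylmethyl cations generated from the alcohols; the ring-forming, intramolecular form with a methyl ether as cation source is the new element. Ring B closes in a six-membered enolexo mode (enamine C=C outside the new ring, trigonal cationic C1 inside it) through a half-chair transition state. C2 is set by the catalyst: in the enamine turned away from the gem-dimethyl carbon the benzyl group covers the Re face of C2, so C1 is delivered to the Si face and should give (2S); C1 is set relative to C2 by the ring, the dimethoxyphenyl group going pseudoaxial and trans to the enaminyl carbon to avoid the peri C8 methoxy group and the C3 substituent, which gives (1R), and the racemic ether carbon is erased on ionization. The step needs attack by C2 only: the (E) alkene holds C2 next to C1 and the silyloxymethyl group away from it, attack by the gamma carbon C4 would make a four-membered ring, and attack by C3 would make a quaternary centre in a five-membered ring and is reversible.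

Step 11
Reactants: 16 (1R,2S)-3-({[tert-butyl(dimethyl)silyl]oxy}methyl)-1-(3,4-dimethoxyphenyl)-6,7,8-trimethoxy-1,2-dihydronaphthalene-2-carbaldehyde
Product: 17 [(1R,2S)-3-({[tert-butyl(dimethyl)silyl]oxy}methyl)-1-(3,4-dimethoxyphenyl)-6,7,8-trimethoxy-1,2-dihydronaphthalen-2-yl]methanol
Conditions: NaBH4, MeOH/CH2Cl2, −20 → 0 °C (crude 16, at once)
Reagents that add atoms: none
Why: Borohydride reduction of the aldehyde at low temperature removes the acidic C2–H before C2 can epimerize or the alkene can shift; no new stereocenter is formed.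

Step 12
Reactants: 17 [(1R,2S)-3-({[tert-butyl(dimethyl)silyl]oxy}methyl)-1-(3,4-dimethoxyphenyl)-6,7,8-trimethoxy-1,2-dihydronaphthalen-2-yl]methanol
Product: 18 [(1R,2S)-1-(3,4-dimethoxyphenyl)-3-(hydroxymethyl)-6,7,8-trimethoxy-1,2-dihydronaphthalen-2-yl]methanol (CNP0274357.1)
Conditions: Bu4NF, THF, 0 °C → rt
Reagents that add atoms: none
Why: Fluoride-mediated cleavage of the silyl ether frees the C3 hydroxymethyl group without touching either stereocenter.

**Compound list**
1 | 3,4,5-trimethoxybenzaldehyde | COc1cc(C=O)cc(OC)c1OC | starting material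
2 | 2-bromo-3,4,5-trimethoxybenzaldehyde | COc1cc(C=O)c(Br)c(OC)c1OC | intermediate
3 | 2-bromo-1-(dimethoxymethyl)-3,4,5-trimethoxybenzene | COC(OC)c1cc(OC)c(OC)c(OC)c1Br | intermediate
4 | 3,4-dimethoxybenzaldehyde (veratraldehyde) | COc1ccc(C=O)cc1OC | starting material
5 | [6-(dimethoxymethyl)-2,3,4-trimethoxyphenyl]lithium | [Li]c1c(C(OC)OC)cc(OC)c(OC)c1OC | intermediate
6 | lithium (3,4-dimethoxyphenyl)[6-(dimethoxymethyl)-2,3,4-trimethoxyphenyl]methanolate (racemic) | [Li]OC(c1ccc(OC)c(OC)c1)c1c(C(OC)OC)cc(OC)c(OC)c1OC | intermediate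
7 | 1-(dimethoxymethyl)-2-[(3,4-dimethoxyphenyl)(methoxy)methyl]-3,4,5-trimethoxybenzene (racemic) | COC(c1ccc(OC)c(OC)c1)c1c(C(OC)OC)cc(OC)c(OC)c1OC | intermediate
8 | 2-[(3,4-dimethoxyphenyl)(methoxy)methyl]-3,4,5-trimethoxybenzaldehyde (racemic) | COC(c1ccc(OC)c(OC)c1)c1c(C=O)cc(OC)c(OC)c1OC | intermediate
9 | dimethyl succinate | COC(=O)CCC(=O)OC | starting material
10 | (3E)-4-{2-[(3,4-dimethoxyphenyl)(methoxy)methyl]-3,4,5-trimethoxyphenyl}-3-(methoxycarbonyl)but-3-enoic acid | COC(c1ccc(OC)c(OC)c1)c1c(/C=C(/C(=O)OC)CC(=O)O)cc(OC)c(OC)c1OC | intermediate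
11 | (3E)-4-{2-[(3,4-dimethoxyphenyl)(methoxy)methyl]-3,4,5-trimethoxyphenyl}-3-(hydroxymethyl)but-3-enoic acid | COC(c1ccc(OC)c(OC)c1)c1c(/C=C(/CO)CC(=O)O)cc(OC)c(OC)c1OC | intermediate
12 | (4E)-4-({2-[(3,4-dimethoxyphenyl)(methoxy)methyl]-3,4,5-trimethoxyphenyl}methylidene)oxolan-2-one | COC(c1ccc(OC)c(OC)c1)c1c(/C=C2/COC(=O)C2)cc(OC)c(OC)c1OC | intermediate
13 | (3E)-4-{2-[(3,4-dimethoxyphenyl)(methoxy)methyl]-3,4,5-trimethoxyphenyl}-3-(hydroxymethyl)-N-methoxy-N-methylbut-3-enamide | COC(c1ccc(OC)c(OC)c1)c1c(/C=C(/CO)CC(=O)N(C)OC)cc(OC)c(OC)c1OC | intermediate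
14 | (3E)-3-({[tert-butyl(dimethyl)silyl]oxy}methyl)-4-{2-[(3,4-dimethoxyphenyl)(methoxy)methyl]-3,4,5-trimethoxyphenyl}-N-methoxy-N-methylbut-3-enamide | COC(c1ccc(OC)c(OC)c1)c1c(/C=C(/CO[Si](C)(C)C(C)(C)C)CC(=O)N(C)OC)cc(OC)c(OC)c1OC | intermediate
15 | (3E)-3-({[tert-butyl(dimethyl)silyl]oxy}methyl)-4-{2-[(3,4-dimethoxyphenyl)(methoxy)methyl]-3,4,5-trimethoxyphenyl}but-3-enal | COC(c1ccc(OC)c(OC)c1)c1c(/C=C(/CO[Si](C)(C)C(C)(C)C)CC=O)cc(OC)c(OC)c1OC | intermediate
16 | (1R,2S)-3-({[tert-butyl(dimethyl)silyl]oxy}methyl)-1-(3,4-dimethoxyphenyl)-6,7,8-trimethoxy-1,2-dihydronaphthalene-2-carbaldehyde | COc1ccc([C@@H]2c3c(cc(OC)c(OC)c3OC)C=C(CO[Si](C)(C)C(C)(C)C)[C@H]2C=O)cc1OC | intermediate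
17 | [(1R,2S)-3-({[tert-butyl(dimethyl)silyl]oxy}methyl)-1-(3,4-dimethoxyphenyl)-6,7,8-trimethoxy-1,2-dihydronaphthalen-2-yl]methanol | COc1ccc([C@@H]2c3c(cc(OC)c(OC)c3OC)C=C(CO[Si](C)(C)C(C)(C)C)[C@H]2CO)cc1OC | intermediate
18 | [(1R,2S)-1-(3,4-dimethoxyphenyl)-3-(hydroxymethyl)-6,7,8-trimethoxy-1,2-dihydronaphthalen-2-yl]methanol | COc1ccc([C@@H]2c3c(cc(OC)c(OC)c3OC)C=C(CO)[C@H]2CO)cc1OC | target

Total step count: 12. Longest linear sequence: 12 steps (1 to 18); compounds 4 and 9 enter as purchased materials.

**Steps most likely to fail**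

1. Step 10 (proposed new method). Ionization may lag behind or outrun enamine formation, so that closure through the enol or an uncatalysed path erodes the facial selectivity. A cis closure followed by epimerization at C2 would give the mirror image, and intermolecular arylation of the cation may compete. The fallback uses an auxiliary and known chemistry; it sets out from half ester 10 and comes back to the route at target 18. The acid of 10 is activated with pivaloyl chloride and Et3N (THF, −20 °C) and acylated onto lithiated (S)-4-benzyl-1,3-oxazolidin-2-one to give methyl (2E)-4-[(4S)-4-benzyl-2-oxo-1,3-oxazolidin-3-yl]-2-(Ar*-methylidene)-4-oxobutanoate F1. TiCl4 and i-Pr2NEt in CH2Cl2 (−78 → 0 °C) form the chelated Z titanium enolate and ionize the benzhydryl methyl ether. The enolate is alkylated by the cation on the face away from the benzyl group (the known SN1 alkylation of titanium enolates of N-acyl oxazolidinones with cationic electrophiles) to give methyl (1R,2S)-2-{[(4S)-4-benzyl-2-oxo-1,3-oxazolidin-3-yl]carbonyl}-1-(3,4-dimethoxyphenyl)-6,7,8-trimethoxy-1,2-dihydronaphthalene-3-carboxylate F2. LiAlH4 in THF at −20 °C then reduces the imide carbonyl and the conjugated ester together to 18 and releases the oxazolidinone.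

2. Step 6. Hydride may attack the aluminium carboxylate (over-reduction to the diol) or add in conjugate fashion, and ring closure to the lactone may be incomplete. The fallback protects the acid as a hindered ester instead of relying on the inertness of the carboxylate; it sets out from 10 and comes back at lactone 12. Boc2O, DMAP (cat.) and t-BuOH convert 10 into 4-tert-butyl 1-methyl (2E)-2-(Ar*-methylidene)butanedioate F3. i-Bu2AlH (2.2 equiv, CH2Cl2, −78 °C) reduces only the methyl ester to give tert-butyl (3E)-4-Ar*-3-(hydroxymethyl)but-3-enoate F4. Brief treatment with t-BuOK (cat.) in THF at 0 °C closes 12 with loss of tert-butanol.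

3. Step 5. Aldol addition beside the bulky ortho diarylmethyl group may be slow, and the hot alkoxide may erode the alkene geometry or shift the double bond. The fallback builds the alkene under neutral conditions; it sets out from aldehyde 8 and comes back at half ester 10. Wittig reaction of 8 with the stabilized ylide dimethyl 2-(triphenylphosphoranylidene)butanedioate (toluene, reflux) gives dimethyl (2E)-2-(Ar*-methylidene)butanedioate F5. LiOH (1 equiv, THF/H2O, 0 °C) then saponifies the unconjugated, less hindered ester selectively to give 10.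

**Further compounds**
F1 | step 10 | methyl (2E)-4-[(4S)-4-benzyl-2-oxo-1,3-oxazolidin-3-yl]-2-({2-[(3,4-dimethoxyphenyl)(methoxy)methyl]-3,4,5-trimethoxyphenyl}methylidene)-4-oxobutanoate | COC(c1ccc(OC)c(OC)c1)c1c(/C=C(/C(=O)OC)CC(=O)N2[C@@H](Cc3ccccc3)COC2=O)cc(OC)c(OC)c1OC
F2 | step 10 | methyl (1R,2S)-2-{[(4S)-4-benzyl-2-oxo-1,3-oxazolidin-3-yl]carbonyl}-1-(3,4-dimethoxyphenyl)-6,7,8-trimethoxy-1,2-dihydronaphthalene-3-carboxylate | COc1ccc([C@@H]2c3c(cc(OC)c(OC)c3OC)C=C(C(=O)OC)[C@H]2C(=O)N2[C@@H](Cc3ccccc3)COC2=O)cc1OC
F3 | step 6 | 4-tert-butyl 1-methyl (2E)-2-({2-[(3,4-dimethoxyphenyl)(methoxy)methyl]-3,4,5-trimethoxyphenyl}methylidene)butanedioate | COC(c1ccc(OC)c(OC)c1)c1c(/C=C(/C(=O)OC)CC(=O)OC(C)(C)C)cc(OC)c(OC)c1OC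
F4 | step 6 | tert-butyl (3E)-4-{2-[(3,4-dimethoxyphenyl)(methoxy)methyl]-3,4,5-trimethoxyphenyl}-3-(hydroxymethyl)but-3-enoate | COC(c1ccc(OC)c(OC)c1)c1c(/C=C(/CO)CC(=O)OC(C)(C)C)cc(OC)c(OC)c1OC
F5 | step 5 | dimethyl (2E)-2-({2-[(3,4-dimethoxyphenyl)(methoxy)methyl]-3,4,5-trimethoxyphenyl}methylidene)butanedioate | COC(c1ccc(OC)c(OC)c1)c1c(/C=C(/C(=O)OC)CC(=O)OC)cc(OC)c(OC)c1OC
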